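**Plan**
- Retrosynthesis: the acid and phenol are unmasked last; the side chain is cut at its C7–C8 bond (sp2–sp3, Negishi) and at its C2=C3 bond (Still–Gennari); the pyran ring is cut at C4–C4a and C3–C2, leaving an O-aryl enol ether and a two-carbon vinyl selenide.
- Forward: 2,3-dimethylhydroquinone → mono-silyl ether → aryl 3-bromopropanoate → aryl enol ether; ring B (pyran) is then annulated onto ring A (benzene) in one operation, and selenoxide elimination in the same flask gives the 2H-chromene; the eleven-carbon alkenyl iodide is joined last.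
- Enabling feature: the ether oxygen O1 on ring A with the free ortho carbon C4a (C8 is blocked by methyl). O1 stabilises a cation at C2, so C4a=C8a–O1=C2 reacts as a cationic 2-oxadiene, and C4a closes ring B.
- Stereochemistry: C2, the only stereocentre, comes from the chiral counter-anion in the key step; 6E comes from syn-carboalumination; 2Z comes from the Still–Gennari olefination.

Key step: step 5

Assumption: the sense of induction of the chiral acid in step 5 cannot be foreseen, so the catalyst enantiomer that delivers the required C2 configuration is the one used (both are accessible).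

**Step 1**
Reactants: 1 2,3-dimethylbenzene-1,4-diol
Product: 2 2,3-dimethyl-4-(triisopropylsilyloxy)phenol
Conditions: iPr3SiCl (1.0 equiv), imidazole, DMF, 0 → 20 °C; bis-ether removed, diol recycled
Reagents that add atoms: triisopropylsilyl chloride, CC(C)[Si](Cl)(C(C)C)C(C)C
Why: Silylation of a phenol with a silyl chloride and imidazole; the diol is C2-symmetric, so the mono-ether is a single constitutional isomer and only the degree of silylation needs stoichiometric control.

**Step 2**
Reactants: 2 2,3-dimethyl-4-(triisopropylsilyloxy)phenol; 3 3-bromopropanoyl chloride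
Product: 4 2,3-dimethyl-4-(triisopropylsilyloxy)phenyl 3-bromopropanoate
Conditions: pyridine (1.1 equiv), CH2Cl2, −20 → 0 °C
Reagents that add atoms: none
Why: O-Acylation of the free phenol by the acid chloride with pyridine as a weak base, kept cold to avoid E1cB loss of HBr to the acrylate.

**Step 3**
Reactants: 4 2,3-dimethyl-4-(triisopropylsilyloxy)phenyl 3-bromopropanoate
Product: 5 [4-(4-bromobut-1-en-2-yloxy)-2,3-dimethylphenoxy]triisopropylsilane
Conditions: Cp2Ti(μ-CH2)(μ-Cl)AlMe2 (Tebbe reagent, 1.2 equiv), pyridine (cat.), THF/toluene, −40 → 0 °C; aq. NaOH quench at −10 °C; basic alumina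
Reagents that add atoms: Tebbe reagent, C[Al-]1(C)C[Ti]([Cl+]1)(C1C=CC=C1)C1C=CC=C1
Why: Tebbe methylenation converts the carbonyl of an aryl ester into the 1,1-disubstituted aryl enol ether, and the non-basic reagent leaves the β-bromide and the silyl ether untouched.

**Step 4**
Reactants: 6 benzeneselenenyl bromide; 7 vinylmagnesium bromide
Product: 8 phenyl vinyl selenide
Conditions: THF, −78 → 0 °C
Reagents that add atoms: none
Why: Nucleophilic substitution at selenium of the selenenyl bromide by the vinyl Grignard reagent.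

**Step 5**
Reactants: 5 [4-(4-bromobut-1-en-2-yloxy)-2,3-dimethylphenoxy]triisopropylsilane; 8 phenyl vinyl selenide
Product: 13 (S)-2-(2-bromoethyl)-2,7,8-trimethyl-6-(triisopropylsilyloxy)-2H-chromene, via O-aryl oxocarbenium ion 9 (not isolated), via selenocarbenium ion 10 (not isolated), via 4-(phenylselanyl)chromane 11 (not isolated), via selenoxide 12 (not isolated)
Conditions: IDPi acid (5 mol%, the enantiomer that delivers 13; imidodiphosphorimidate from two homochiral 3,3'-bis[3,5-bis(trifluoromethyl)phenyl]-BINOL units, N-SO2CF3 groups), toluene, −60 °C, 5 added over 6 h by syringe pump to a fourfold excess of 8; Et3N quench at −60 °C; then NaHCO3, NaIO4 (6 equiv), THF/MeOH/H2O, 0 → 20 °C, dark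
Reagents that add atoms: none
Why: Proposed new method: a catalytic asymmetric oxa-Povarov reaction in which the confined acid protonates the terminal CH2 of 5 to give the O-aryl ketoxocarbenium ion 9 as a contact ion pair with the chiral anion, the CH2 terminus of 8 adds to C2 (bond C2–C3) to give the selenium-stabilised cation 10, and the arene carbon C4a attacks C4 (bond C4–C4a) before rearomatisation returns the proton to the catalyst and leaves selenide 11. The closest known reaction types are the racemic Lewis-acid-mediated oxa-Povarov reaction of aryl oxocarbenium ions with alkenes, the chiral-phosphoric-acid Povarov reaction of N-aryl iminium ions with vinyl ethers, and imidodiphosphorimidate catalysis of ketone-derived oxocarbenium ions in which methyl is told apart from a primary alkyl group. Ring B closes as the second half of a stepwise cationic [4+2] addition across the 2-oxadiene C4a=C8a–O1=C2: a 6-exo-trig attack on the selenocarbenium carbon by the aromatic C4a=C8a bond, which lies inside the new ring. C2 is set in the first C–C bond formation by the chiral counter-anion, which must leave the Re face of 9 (O > CH2CH2Br > CH3) open to 8; this gives the arrangement written (2R) in 11 and (S) in 13 and in the target, the letter changing only because the saturated C3 of 11 ranks below the bromoethyl group whereas the sp2 C3 of 13 and of the target ranks above the side chain, while C4 forms as both epimers and becomes sp2 in the same flask. Periodate then oxidises selenium only, and the benzylic selenoxide 12 undergoes the known syn-elimination through a five-membered cyclic transition state towards C3, the only carbon with β-hydrogens, so C3=C4 forms under neutral conditions without touching C2. The step needs attack of 8 through its CH2 end (secured by selenium stabilisation of the cation at the other carbon), closure at C4a (the only free position ortho to O1 and the only one that gives a six-membered ring), and capture of 9 by 8 in preference to a second molecule of 5 (secured by slow addition of 5 to excess 8 at −60 °C).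

**Step 6**
Reactants: 13 (S)-2-(2-bromoethyl)-2,7,8-trimethyl-6-(triisopropylsilyloxy)-2H-chromene
Product: 14 (S)-2-(2-iodoethyl)-2,7,8-trimethyl-6-(triisopropylsilyloxy)-2H-chromene
Conditions: NaI (8 equiv), acetone, 20 °C, dark
Reagents that add atoms: sodium iodide, [Na+].[I-]
Why: Finkelstein halide exchange (SN2 at the primary carbon) driven by precipitation of NaBr, run at room temperature in the dark to avoid electrocyclic ring opening of the 2H-chromene, which would racemise C2.

**Step 7**
Reactants: 15 pent-4-yn-1-ol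
Product: 17 (E)-5-iodo-4-methylpent-4-en-1-ol, via alkenylalane 16 (not isolated)
Conditions: AlMe3 (3 equiv), Cp2ZrCl2 (0.25 equiv), CH2Cl2, 0 → 20 °C; then I2, THF, −30 → 0 °C
Reagents that add atoms: trimethylaluminium, C[Al](C)C; iodine, [I][I]
Why: Zirconium-catalysed carboalumination (Negishi) adds Me–Al syn across the terminal alkyne with methyl on the internal carbon, and iodinolysis of the C–Al bond with retention fixes the E geometry.

**Step 8**
Reactants: 17 (E)-5-iodo-4-methylpent-4-en-1-ol
Product: 18 (E)-5-iodo-4-methylpent-4-enal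
Conditions: Dess–Martin periodinane, NaHCO3, CH2Cl2, 0 → 20 °C
Reagents that add atoms: none
Why: Dess–Martin oxidation of the primary alcohol to the aldehyde under buffered conditions that leave the alkenyl iodide intact.

**Step 9**
Reactants: 19 methyl 2-[bis(2,2,2-trifluoroethoxy)phosphoryl]acetate; 20 5-bromo-2-methylpent-2-ene
Product: 22 methyl 2-[bis(2,2,2-trifluoroethoxy)phosphoryl]-6-methylhept-5-enoate (racemic), via sodium phosphonoacetate 21 (not isolated)
Conditions: NaH, DMF, 0 °C; then 20, NaI (10 mol%), 50 °C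
Reagents that add atoms: none
Why: C-Alkylation of the stabilised phosphonoacetate anion 21 by the primary bromide (SN2, iodide catalysis); the new α-stereocentre is racemic and is destroyed in step 10.

**Step 10**
Reactants: 22 methyl 2-[bis(2,2,2-trifluoroethoxy)phosphoryl]-6-methylhept-5-enoate; 18 (E)-5-iodo-4-methylpent-4-enal
Product: 24 methyl (2Z,6E)-7-iodo-6-methyl-2-(4-methylpent-3-en-1-yl)hepta-2,6-dienoate, via potassium phosphonate carbanion 23 (not isolated)
Conditions: KN(SiMe3)2, 18-crown-6, THF, −78 °C; then 18, −78 °C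
Reagents that add atoms: none
Why: Still–Gennari olefination: the bis(trifluoroethyl) phosphonate under dissociating conditions eliminates fast from the kinetically formed adduct and should give the Z-trisubstituted enoate with the ester cis to the chain, while the alkenyl iodide is inert.

**Step 11**
Reactants: 14 (S)-2-(2-iodoethyl)-2,7,8-trimethyl-6-(triisopropylsilyloxy)-2H-chromene; 24 methyl (2Z,6E)-7-iodo-6-methyl-2-(4-methylpent-3-en-1-yl)hepta-2,6-dienoate
Product: 26 methyl (2Z,6E)-6-methyl-2-(4-methylpent-3-en-1-yl)-9-[(2S)-2,7,8-trimethyl-6-(triisopropylsilyloxy)-2H-chromen-2-yl]nona-2,6-dienoate, via alkylzinc iodide 25 (not isolated)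
Conditions: Zn dust (activated with BrCH2CH2Br and Me3SiCl), LiCl, THF, 25 °C; then 24, Pd(PPh3)4 (5 mol%), 25 °C, dark
Reagents that add atoms: none
Why: Negishi coupling: zinc inserts into the primary C–I bond, and palladium-catalysed coupling of the alkylzinc 25 with the alkenyl iodide proceeds with retention of both alkene geometries and tolerates the ester, the silyl ether and the chromene.

**Step 12**
Reactants: 26 methyl (2Z,6E)-6-methyl-2-(4-methylpent-3-en-1-yl)-9-[(2S)-2,7,8-trimethyl-6-(triisopropylsilyloxy)-2H-chromen-2-yl]nona-2,6-dienoate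
Product: 28 (2Z,6E)-9-[(2S)-6-hydroxy-2,7,8-trimethyl-2H-chromen-2-yl]-6-methyl-2-(4-methylpent-3-en-1-yl)nona-2,6-dienoic acid (target), via phenol methyl ester 27 (not isolated)
Conditions: Bu4NF (1.2 equiv), THF, 0 °C; then LiOH·H2O (6 equiv), MeOH/H2O, degassed, 35 °C, dark; 0.5 M HCl to pH 4 at 0 °C
Reagents that add atoms: lithium hydroxide (supplies one carboxyl oxygen), [Li+].[OH-]
Why: Fluoride cleaves the aryl silyl ether and hydroxide saponifies the methyl ester by addition–elimination at the acyl carbon under mild, oxygen-free conditions in the dark, which should leave the Z-alkene, the chromene and C2 unchanged.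

**Compound list**
1 | 2,3-dimethylbenzene-1,4-diol | Cc1c(O)ccc(O)c1C | starting material
2 | 2,3-dimethyl-4-(triisopropylsilyloxy)phenol | Cc1c(O)ccc(O[Si](C(C)C)(C(C)C)C(C)C)c1C | intermediate
3 | 3-bromopropanoyl chloride | O=C(Cl)CCBr | starting material
4 | 2,3-dimethyl-4-(triisopropylsilyloxy)phenyl 3-bromopropanoate | O=C(CCBr)Oc1ccc(O[Si](C(C)C)(C(C)C)C(C)C)c(C)c1C | intermediate
5 | [4-(4-bromobut-1-en-2-yloxy)-2,3-dimethylphenoxy]triisopropylsilane | C=C(CCBr)Oc1ccc(O[Si](C(C)C)(C(C)C)C(C)C)c(C)c1C | intermediate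
6 | benzeneselenenyl bromide | Br[Se]c1ccccc1 | starting material
7 | vinylmagnesium bromide | C=C[Mg]Br | starting material
8 | phenyl vinyl selenide | C=C[Se]c1ccccc1 | intermediate
9 | (4-bromobutan-2-ylidene)[2,3-dimethyl-4-(triisopropylsilyloxy)phenyl]oxonium (O-aryl oxocarbenium ion, paired with the chiral anion) | CC(CCBr)=[O+]c1ccc(O[Si](C(C)C)(C(C)C)C(C)C)c(C)c1C | intermediate
10 | selenocarbenium ion, (R) at the new quaternary carbon: [(3R)-5-bromo-3-methyl-3-(aryloxy)pentylidene](phenyl)selenonium, aryl = 2,3-dimethyl-4-(triisopropylsilyloxy)phenyl | BrCC[C@@](C)(CC=[Se+]c1ccccc1)Oc1ccc(O[Si](C(C)C)(C(C)C)C(C)C)c(C)c1C | intermediate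
11 | (2R,4RS)-2-(2-bromoethyl)-2,7,8-trimethyl-4-(phenylselanyl)-6-(triisopropylsilyloxy)chromane (both C4 epimers) | BrCC[C@@]1(C)CC([Se]c2ccccc2)c2cc(O[Si](C(C)C)(C(C)C)C(C)C)c(C)c(C)c2O1 | intermediate
12 | selenoxide of 11, (2R), mixture at C4 and Se | BrCC[C@@]1(C)CC([Se](=O)c2ccccc2)c2cc(O[Si](C(C)C)(C(C)C)C(C)C)c(C)c(C)c2O1 | intermediate
13 | (S)-2-(2-bromoethyl)-2,7,8-trimethyl-6-(triisopropylsilyloxy)-2H-chromene | BrCC[C@@]1(C)C=Cc2cc(O[Si](C(C)C)(C(C)C)C(C)C)c(C)c(C)c2O1 | intermediate
14 | (S)-2-(2-iodoethyl)-2,7,8-trimethyl-6-(triisopropylsilyloxy)-2H-chromene | ICC[C@@]1(C)C=Cc2cc(O[Si](C(C)C)(C(C)C)C(C)C)c(C)c(C)c2O1 | intermediate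
15 | pent-4-yn-1-ol | C#CCCCO | starting material
16 | (E)-alkenylalane: dimethylaluminium alkoxide of (E)-5-(dimethylalumanyl)-4-methylpent-4-en-1-ol | C[Al](C)OCCC/C(C)=C/[Al](C)C | intermediate
17 | (E)-5-iodo-4-methylpent-4-en-1-ol | OCCC/C(C)=C/I | intermediate
18 | (E)-5-iodo-4-methylpent-4-enal | O=CCC/C(C)=C/I | intermediate
19 | methyl 2-[bis(2,2,2-trifluoroethoxy)phosphoryl]acetate | COC(=O)CP(=O)(OCC(F)(F)F)OCC(F)(F)F | starting material
20 | 5-bromo-2-methylpent-2-ene | CC(C)=CCCBr | starting material
21 | sodium salt of 19 (phosphonoacetate carbanion) | [Na+].COC(=O)[CH-]P(=O)(OCC(F)(F)F)OCC(F)(F)F | intermediate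
22 | methyl 2-[bis(2,2,2-trifluoroethoxy)phosphoryl]-6-methylhept-5-enoate (racemic) | COC(=O)C(CCC=C(C)C)P(=O)(OCC(F)(F)F)OCC(F)(F)F | intermediate
23 | potassium salt of 22 (phosphonate carbanion) | [K+].COC(=O)[C-](CCC=C(C)C)P(=O)(OCC(F)(F)F)OCC(F)(F)F | intermediate
24 | methyl (2Z,6E)-7-iodo-6-methyl-2-(4-methylpent-3-en-1-yl)hepta-2,6-dienoate | COC(=O)/C(CCC=C(C)C)=C\CC/C(C)=C/I | intermediate
25 | iodo{2-[(2S)-2,7,8-trimethyl-6-(triisopropylsilyloxy)-2H-chromen-2-yl]ethyl}zinc | I[Zn]CC[C@@]1(C)C=Cc2cc(O[Si](C(C)C)(C(C)C)C(C)C)c(C)c(C)c2O1 | intermediate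
26 | methyl (2Z,6E)-6-methyl-2-(4-methylpent-3-en-1-yl)-9-[(2S)-2,7,8-trimethyl-6-(triisopropylsilyloxy)-2H-chromen-2-yl]nona-2,6-dienoate | CC(C)=CCC/C(=C/CC/C(C)=C/CC[C@@]1(C)C=Cc2cc(O[Si](C(C)C)(C(C)C)C(C)C)c(C)c(C)c2O1)C(=O)OC | intermediate
27 | methyl (2Z,6E)-9-[(2S)-6-hydroxy-2,7,8-trimethyl-2H-chromen-2-yl]-6-methyl-2-(4-methylpent-3-en-1-yl)nona-2,6-dienoate | CC(C)=CCC/C(=C/CC/C(C)=C/CC[C@@]1(C)C=Cc2cc(O)c(C)c(C)c2O1)C(=O)OC | intermediate
28 | (2Z,6E)-9-[(2S)-6-hydroxy-2,7,8-trimethyl-2H-chromen-2-yl]-6-methyl-2-(4-methylpent-3-en-1-yl)nona-2,6-dienoic acid | CC(C)=CCC/C(=C/CC/C(C)=C/CC[C@@]1(C)C=Cc2cc(O)c(C)c(C)c2O1)C(=O)O | target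

**Count**
Total steps: 12. Longest linear sequence: 7 steps (1, 2, 3, 5, 6, 11, 12).

**Steps most likely to fail**

1. Step 5 (Proposed new method). The ion pair may discriminate the two faces of the ketoxocarbenium ion poorly, the enol ether may condense with itself, the acid may oligomerise the vinyl selenide, or benzeneselenenic acid may add back to the electron-rich chromene during the oxidation stage. The fallback uses known chemistry, sets out from phenol 2 and comes back to the route at bromide 13. Vinylmagnesium bromide 7 is added to commercial 4-bromobutan-2-one with CeCl3 (THF, −78 °C) to give racemic 5-bromo-3-methylpent-1-en-3-ol F1, which is converted with n-BuLi and ClCO2Me into methyl 5-bromo-3-methylpent-1-en-3-yl carbonate F2. Asymmetric Tsuji–Trost etherification of 2 with F2 (Pd2(dba)3·CHCl3, the C2-symmetric N,N'-(cyclohexane-1,2-diyl)bis[2-(diphenylphosphino)benzamide] ligand in the enantiomer that gives the (S) ether, CH2Cl2, 20 °C) should give the tertiary aryl allyl ether F3. Hydroboration with 9-BBN and buffered NaBO3·4H2O oxidation give the primary alcohol F4. Oxidation with TEMPO/PhI(OAc)2 in MeCN/H2O gives the 3-aryloxy acid F5. Friedel–Crafts ring closure at C4a with (CF3CO)2O (CH2Cl2, 0 °C) gives the chroman-4-one F6. NaBH4 reduction gives the chroman-4-ol F7, and dehydration with methanesulfonyl chloride/Et3N at 0 °C gives 13.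

2. Step 11. Zinc insertion may be slow, and the alkylzinc may be lost by protonolysis or homocoupling before it transmetalates. The fallback sets out from iodide 14 and comes back at 26. Lithium–iodine exchange with t-BuLi (Et2O, −78 °C) gives the alkyllithium F8, which is trapped at −78 °C with B-methoxy-9-borabicyclo[3.3.1]nonane as the lithium borinate F9. This is coupled with 24 in a B-alkyl Suzuki–Miyaura reaction (PdCl2(dppf), aq. K3PO4, DMF, 20 °C) to give 26.

3. Step 12. Saponification of the hindered enoate may be slow, and prolonged base may isomerise the Z-alkene or let the phenolate oxidise in air. The fallback sets out from 24 and comes back at target 28. The ester is hydrolysed at the robust stage of 24 (LiOH, THF/MeOH/H2O) to the acid F10, which is protected as its triisopropylsilyl ester F11 (iPr3SiCl, imidazole). Negishi coupling of F11 with alkylzinc 25 under the conditions of step 11 gives the bis-silyl compound F12, and Bu4NF in THF at 0 °C then releases phenol and acid together to give 28 without any hydroxide step.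

**Further compounds**
F1 | step 5 | 5-bromo-3-methylpent-1-en-3-ol (racemic) | C=CC(C)(O)CCBr
F2 | step 5 | methyl 5-bromo-3-methylpent-1-en-3-yl carbonate (racemic) | C=CC(C)(CCBr)OC(=O)OC
F3 | step 5 | {4-[(3S)-5-bromo-3-methylpent-1-en-3-yl]oxy-2,3-dimethylphenoxy}triisopropylsilane | BrCC[C@@](C)(C=C)Oc1ccc(O[Si](C(C)C)(C(C)C)C(C)C)c(C)c1C
F4 | step 5 | (3R)-5-bromo-3-[2,3-dimethyl-4-(triisopropylsilyloxy)phenoxy]-3-methylpentan-1-ol | BrCC[C@@](C)(CCO)Oc1ccc(O[Si](C(C)C)(C(C)C)C(C)C)c(C)c1C
F5 | step 5 | (3R)-5-bromo-3-[2,3-dimethyl-4-(triisopropylsilyloxy)phenoxy]-3-methylpentanoic acid | BrCC[C@@](C)(CC(=O)O)Oc1ccc(O[Si](C(C)C)(C(C)C)C(C)C)c(C)c1C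
F6 | step 5 | (2R)-2-(2-bromoethyl)-2,7,8-trimethyl-6-(triisopropylsilyloxy)chroman-4-one | BrCC[C@@]1(C)CC(=O)c2cc(O[Si](C(C)C)(C(C)C)C(C)C)c(C)c(C)c2O1
F7 | step 5 | (2R,4RS)-2-(2-bromoethyl)-2,7,8-trimethyl-6-(triisopropylsilyloxy)chroman-4-ol | BrCC[C@@]1(C)CC(O)c2cc(O[Si](C(C)C)(C(C)C)C(C)C)c(C)c(C)c2O1
F8 | step 11 | {2-[(2S)-2,7,8-trimethyl-6-(triisopropylsilyloxy)-2H-chromen-2-yl]ethyl}lithium | [Li]CC[C@@]1(C)C=Cc2cc(O[Si](C(C)C)(C(C)C)C(C)C)c(C)c(C)c2O1
F9 | step 11 | lithium B-methoxy-B-{2-[(2S)-2,7,8-trimethyl-6-(triisopropylsilyloxy)-2H-chromen-2-yl]ethyl}-9-borabicyclo[3.3.1]nonan-9-uide | [Li+].CO[B-]1(CC[C@@]2(C)C=Cc3cc(O[Si](C(C)C)(C(C)C)C(C)C)c(C)c(C)c3O2)C2CCCC1CCC2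
F10 | step 12 | (2Z,6E)-7-iodo-6-methyl-2-(4-methylpent-3-en-1-yl)hepta-2,6-dienoic acid | OC(=O)/C(CCC=C(C)C)=C\CC/C(C)=C/I
F11 | step 12 | triisopropylsilyl (2Z,6E)-7-iodo-6-methyl-2-(4-methylpent-3-en-1-yl)hepta-2,6-dienoate | CC(C)[Si](OC(=O)/C(CCC=C(C)C)=C\CC/C(C)=C/I)(C(C)C)C(C)C
F12 | step 12 | triisopropylsilyl (2Z,6E)-6-methyl-2-(4-methylpent-3-en-1-yl)-9-[(2S)-2,7,8-trimethyl-6-(triisopropylsilyloxy)-2H-chromen-2-yl]nona-2,6-dienoate | CC(C)=CCC/C(=C/CC/C(C)=C/CC[C@@]1(C)C=Cc2cc(O[Si](C(C)C)(C(C)C)C(C)C)c(C)c(C)c2O1)C(=O)O[Si](C(C)C)(C(C)C)C(C)C
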